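**Retrosynthetic overview**

1. Target 36 is an ent-labdane: a trans-decalin (ring A = C1–C5, C10; ring B = C5–C10) with the quaternary C4 (equatorial C18 angelate, axial C19 methyl), the tertiary C8 carbinol, and the C9 side chain C11–C16 with the C13 methyl and C15 hydroxyl.
2. The strategy rests on the C5–C10 ring fusion that carries the angular methyl C20 next to the C9–C11 branch. This is read as an (E)-3-methyl-2-enal (C11, C9=C10, C20) tied through C1–C3 and the quaternary C4 to a butadiene C5=C6–C7=C8, so that one intramolecular Diels–Alder reaction forms C5–C10 and C8–C9 and closes rings B and A together.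
3. Before it: C4 comes from malonate alkylation and lipase desymmetrisation of the derived propane-1,3-diol, the (E)-enal from Cp2ZrCl2-catalysed carboalumination of 5-chloropent-1-yne, and the diene from allylphosphonate olefination.
4. After it: C6=C7 is saturated and the aldehyde is dehydrogenated to the C8=C9 enal, which marks C8 without an allylic oxidation that would compete with the tertiary C5–H. C11–C12 is then made by copper-catalysed allylic coupling with the C12–C16 Grignard reagent from (R)-2-methylbutane-1,4-diol, and hydroboration, oxidation, methylenation, epoxidation and hydride opening set C9 and the C8 carbinol.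
5. End: debenzylation, angeloylation of C18–OH, desilylation of C15–O.

Key step: step 12

Remark: labdane numbering (C1–C20) is used for all carbons, also in the acyclic intermediates.
Assumption: the lipase of step 5 is taken to give the (R)-monoacetate 9; should it give the antipode, the free arm is silylated, the acetate arm cleaved and benzylated and the silyl group removed, which leads to the same alcohol 11 with two more steps.
Assumption: the (S)-prolinol-derived oxazaborolidinium ion is taken to be the antipode that exposes the C9-Re/C10-Si face of the enal in step 12; if the sense is the opposite, the (R)-catalyst is used.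

**Route**

Step 1
Reactants: 1 5-chloropent-1-yne
Product: 3 (E)-6-chloro-3-methylhex-2-en-1-ol, via alkenylalane 2 (not isolated)
Conditions: Me3Al (2 equiv), Cp2ZrCl2 (0.25 equiv), CH2Cl2, 0 °C to rt; then (CH2O)n, THF, rt
Reagents that add atoms: trimethylaluminium C[Al](C)C; formaldehyde (as paraformaldehyde) C=O
Why: Negishi carboalumination adds CH3–Al syn across the terminal alkyne with aluminium at the terminus and the alkenylalane is hydroxymethylated with retention, so the trisubstituted alkene that becomes the dienophile C9=C10 should be formed as the (E)-isomer only, with C20 cis to C11.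

Step 2
Reactants: 3 (E)-6-chloro-3-methylhex-2-en-1-ol
Product: 4 (E)-tert-butyl[(6-chloro-3-methylhex-2-en-1-yl)oxy]diphenylsilane
Conditions: TBDPSCl, imidazole, CH2Cl2, 0 °C to rt
Reagents that add atoms: tert-butyl(chloro)diphenylsilane CC(C)(C)[Si](Cl)(c1ccccc1)c1ccccc1
Why: Silylation of the primary allylic alcohol gives an ether that should survive the enolate alkylation, the hydride reduction and the acid-catalysed benzylation that follow.

Step 3
Reactants: 5 diethyl methylmalonate; 4 (E)-tert-butyl[(6-chloro-3-methylhex-2-en-1-yl)oxy]diphenylsilane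
Product: 7 diethyl 2-[(E)-6-(tert-butyldiphenylsilyloxy)-4-methylhex-4-en-1-yl]-2-methylmalonate, via sodium enolate 6 (not isolated)
Conditions: NaH, DMF, 0 °C; then 4, 80 °C
Reagents that add atoms: none
Why: Malonic ester alkylation (SN2 of the malonate anion on the primary chloride) builds the quaternary carbon C4 with its methyl, the C1–C3 tether and two equivalent carboxyl arms.

Step 4
Reactants: 7 diethyl 2-[(E)-6-(tert-butyldiphenylsilyloxy)-4-methylhex-4-en-1-yl]-2-methylmalonate
Product: 8 2-[(E)-6-(tert-butyldiphenylsilyloxy)-4-methylhex-4-en-1-yl]-2-methylpropane-1,3-diol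
Conditions: LiAlH4, THF, 0 °C to rt
Reagents that add atoms: none
Why: Hydride reduction of both esters gives the prochiral 2,2-disubstituted propane-1,3-diol and leaves the silyl ether and the alkene untouched.

Step 5
Reactants: 8 2-[(E)-6-(tert-butyldiphenylsilyloxy)-4-methylhex-4-en-1-yl]-2-methylpropane-1,3-diol
Product: 9 (2R,6E)-8-(tert-butyldiphenylsilyloxy)-2-(hydroxymethyl)-2,6-dimethyloct-6-en-1-yl acetate
Conditions: lipase from Pseudomonas fluorescens, vinyl acetate, i-Pr2O, rt, stopped at the monoacetate
Reagents that add atoms: vinyl acetate C=COC(C)=O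
Why: Lipase-catalysed irreversible transesterification (desymmetrisation of a prochiral propane-1,3-diol) should acetylate one enantiotopic hydroxymethyl group, the enzyme telling the methyl group from the long chain, and this sets the quaternary centre C4.

Step 6
Reactants: 9 (2R,6E)-8-(tert-butyldiphenylsilyloxy)-2-(hydroxymethyl)-2,6-dimethyloct-6-en-1-yl acetate
Product: 10 (2R,6E)-2-(benzyloxymethyl)-8-(tert-butyldiphenylsilyloxy)-2,6-dimethyloct-6-en-1-yl acetate
Conditions: BnOC(=NH)CCl3, TfOH (5 mol%), CH2Cl2–cyclohexane, 0 °C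
Reagents that add atoms: benzyl 2,2,2-trichloroacetimidate N=C(OCc1ccccc1)C(Cl)(Cl)Cl
Why: Acid-catalysed imidate benzylation protects the future C18 oxygen without the basic conditions under which 1,3-acyl migration between the two arms would racemise C4.

Step 7
Reactants: 10 (2R,6E)-2-(benzyloxymethyl)-8-(tert-butyldiphenylsilyloxy)-2,6-dimethyloct-6-en-1-yl acetate
Product: 11 (2S,6E)-2-(benzyloxymethyl)-8-(tert-butyldiphenylsilyloxy)-2,6-dimethyloct-6-en-1-ol
Conditions: K2CO3 (cat.), MeOH, rt
Reagents that add atoms: none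
Why: Base-catalysed methanolysis removes the acetate, and C4 is no longer at risk because its two arms are now chemically different.

Step 8
Reactants: 11 (2S,6E)-2-(benzyloxymethyl)-8-(tert-butyldiphenylsilyloxy)-2,6-dimethyloct-6-en-1-ol
Product: 12 (2R,6E)-2-(benzyloxymethyl)-8-(tert-butyldiphenylsilyloxy)-2,6-dimethyloct-6-enal
Conditions: Dess–Martin periodinane, CH2Cl2, rt
Reagents that add atoms: none
Why: Dess–Martin oxidation of the neopentyl alcohol gives the C5 aldehyde, which cannot epimerise because its α-carbon C4 is quaternary.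

Step 9
Reactants: 12 (2R,6E)-2-(benzyloxymethyl)-8-(tert-butyldiphenylsilyloxy)-2,6-dimethyloct-6-enal
Product: 13 tert-butyl{[(2E,7S,8E)-7-(benzyloxymethyl)-3,7-dimethylundeca-2,8,10-trien-1-yl]oxy}diphenylsilane
Conditions: CH2=CHCH2P(O)(OEt)2, n-BuLi, THF, −78 °C; then 12, DMPU, −78 °C to rt
Reagents that add atoms: diethyl allylphosphonate C=CCP(=O)(OCC)OCC
Why: Horner–Wadsworth–Emmons olefination with the lithiated allylphosphonate should deliver the terminal 1,3-diene C5=C6–C7=C8 with the (E)-C5=C6 geometry that the cycloaddition needs.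

Step 10
Reactants: 13 tert-butyl{[(2E,7S,8E)-7-(benzyloxymethyl)-3,7-dimethylundeca-2,8,10-trien-1-yl]oxy}diphenylsilane
Product: 14 (2E,7S,8E)-7-(benzyloxymethyl)-3,7-dimethylundeca-2,8,10-trien-1-ol
Conditions: Bu4NF, THF, rt
Reagents that add atoms: none
Why: Fluoride-induced desilylation frees the allylic alcohol and leaves the benzyl ether and the diene untouched.

Step 11
Reactants: 14 (2E,7S,8E)-7-(benzyloxymethyl)-3,7-dimethylundeca-2,8,10-trien-1-ol
Product: 15 (2E,7S,8E)-7-(benzyloxymethyl)-3,7-dimethylundeca-2,8,10-trienal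
Conditions: MnO2, CH2Cl2, rt
Reagents that add atoms: none
Why: Manganese dioxide oxidises only the allylic alcohol and should give the (E)-enal dienophile without isomerising the trisubstituted double bond.

Step 12
Reactants: 15 (2E,7S,8E)-7-(benzyloxymethyl)-3,7-dimethylundeca-2,8,10-trienal
Product: 16 (4S,5S,9R,10R)-18-benzyloxy-12,13,14,15,16,17-hexanorlabd-6-en-11-al
Conditions: (S)-B-(o-tolyl)oxazaborolidine from (S)-α,α-diphenylprolinol, Tf2NH (20 mol% each), CH2Cl2, −78 to −20 °C
Reagents that add atoms: none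
Why: Proposed new method: the N-protonated oxazaborolidine binds the formyl oxygen of 15 and lowers the LUMO of the C9=C10 enal, which then adds suprafacially to the s-cis diene C5=C6–C7=C8 in a concerted, asynchronous [4+2] cycloaddition whose C5–C10 bond is the more advanced; the closest known reaction types are the oxazaborolidinium-catalysed intramolecular Diels–Alder reaction of decatrienals with less substituted enal dienophiles and the achiral Lewis-acid-promoted cyclisation of 1,7,9-decatrienes that carry a trisubstituted dienophile, and what has not been shown is the chiral cation on a β,β-disubstituted enal. Ring B (C5–C6–C7–C8–C9–C10) is the six-membered cycloadduct ring formed directly by the [4+2] union, and ring A (C1–C2–C3–C4–C5–C10) closes in the same event as the fused ring of the tethered cycloaddition, because the chain C1–C4, held in a chair and exo to the diene, spans C10 and C5. C10 and C9 are fixed relative to each other by the (E)-geometry of the dienophile (C20 cis to C11), C5 relative to C10 by the formyl-endo transition state (trans ring fusion, H5 anti to C20), and the three together relative to the existing C4 centre by the catalyst, which has to present the C9-Re/C10-Si face of the enal to the diene. The step needs endo selectivity and one enal face: coordination of the formyl group to boron secures the first, and the second rests on the chiral cation acting in the same sense as the weak substrate preference that keeps CH2OBn equatorial and leaves the smaller C19 methyl 1,3-diaxial to C20.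

Step 13
Reactants: 16 (4S,5S,9R,10R)-18-benzyloxy-12,13,14,15,16,17-hexanorlabd-6-en-11-al
Product: 17 (4S,5S,9R,10R)-18-benzyloxy-12,13,14,15,16,17-hexanorlabdan-11-al
Conditions: H2 (1 atm), Pd/C, pyridine (0.5 equiv), EtOAc, rt
Reagents that add atoms: none
Why: Heterogeneous hydrogenation saturates C6=C7, which has served its purpose once both rings are closed, and the pyridine-moderated catalyst should spare the benzyl ether and the aldehyde.

Step 14
Reactants: 17 (4S,5S,9R,10R)-18-benzyloxy-12,13,14,15,16,17-hexanorlabdan-11-al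
Product: 18 (4S,5S,10R)-18-benzyloxy-12,13,14,15,16,17-hexanorlabd-8-en-11-al
Conditions: IBX, 4-methoxypyridine N-oxide, DMSO, rt
Reagents that add atoms: none
Why: IBX dehydrogenation through the enol of the aldehyde can only introduce C8=C9 because C10 is quaternary, which marks C8 unambiguously for oxygenation (an allylic oxidation of C6=C7 would have had to compete with the axial tertiary C5–H) at the price of the C9 centre, which is restored in step 20.

Step 15
Reactants: 18 (4S,5S,10R)-18-benzyloxy-12,13,14,15,16,17-hexanorlabd-8-en-11-al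
Product: 19 (4S,5S,10R)-18-benzyloxy-12,13,14,15,16,17-hexanorlabd-8-en-11-ol
Conditions: NaBH4, CeCl3·7H2O, MeOH, 0 °C
Reagents that add atoms: none
Why: Luche reduction delivers hydride to the carbonyl carbon only and gives the primary allylic alcohol.

Step 16
Reactants: 19 (4S,5S,10R)-18-benzyloxy-12,13,14,15,16,17-hexanorlabd-8-en-11-ol
Product: 20 (4S,5S,10R)-18-benzyloxy-11-bromo-12,13,14,15,16,17-hexanorlabd-8-ene
Conditions: CBr4, PPh3, CH2Cl2, 0 °C
Reagents that add atoms: carbon tetrabromide BrC(Br)(Br)Br
Why: Appel bromination turns the primary allylic alcohol into the bromide under neutral conditions and the double bond should stay in the ring position C8=C9.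

Step 17
Reactants: 21 (R)-2-methylbutane-1,4-diol
Product: 22 (R)-4-(tert-butyldiphenylsilyloxy)-2-methylbutan-1-ol
Conditions: TBDPSCl (1.0 equiv), imidazole, CH2Cl2, −20 °C
Reagents that add atoms: tert-butyl(chloro)diphenylsilane CC(C)(C)[Si](Cl)(c1ccccc1)c1ccccc1
Why: Silylation with a bulky chlorosilane at low temperature should prefer the hydroxyl remote from the methyl branch (the future C15–OH), and the minor regioisomer and the bis-silyl ether are removed by chromatography.

Step 18
Reactants: 22 (R)-4-(tert-butyldiphenylsilyloxy)-2-methylbutan-1-ol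
Product: 23 (R)-(4-bromo-3-methylbutoxy)(tert-butyl)diphenylsilane
Conditions: CBr4, PPh3, CH2Cl2, 0 °C
Reagents that add atoms: carbon tetrabromide BrC(Br)(Br)Br
Why: Appel bromination of the remaining primary alcohol gives the C12 electrophile without touching the C13 stereocentre.

Step 19
Reactants: 23 (R)-(4-bromo-3-methylbutoxy)(tert-butyl)diphenylsilane; 20 (4S,5S,10R)-18-benzyloxy-11-bromo-12,13,14,15,16,17-hexanorlabd-8-ene
Product: 25 (4S,5S,10R,13S)-18-benzyloxy-15-(tert-butyldiphenylsilyloxy)-17-norlabd-8-ene, via Grignard reagent 24 (not isolated)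
Conditions: Mg, THF, 45 °C; then Li2CuCl4 (5 mol%), 20, THF, −78 to 0 °C
Reagents that add atoms: none
Why: Copper-catalysed Grignard cross-coupling of Kochi–Schlosser type forms C11–C12, since under dialkylcuprate conditions the allylcopper intermediate should collapse at the primary terminus C11 and not at the ring carbon C8, so that C8=C9 stays in place and the C13 centre, β to magnesium, is carried in unchanged.

Step 20
Reactants: 25 (4S,5S,10R,13S)-18-benzyloxy-15-(tert-butyldiphenylsilyloxy)-17-norlabd-8-ene
Product: 27 (4S,5S,8S,9S,10R,13S)-18-benzyloxy-15-(tert-butyldiphenylsilyloxy)-17-norlabdan-8-ol, via alkylborane 26 (not isolated)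
Conditions: BH3·THF, THF, 0 °C to rt; then NaOH, H2O2, 0 °C
Reagents that add atoms: hydrogen peroxide OO
Why: Hydroboration–oxidation places boron on the less substituted C8 and hydrogen on C9 in a syn addition from the face anti to the axial angular methyl C20, which should set C9 (H9 anti to C20, side chain equatorial) and gives an equatorial C8 alcohol whose configuration is of no consequence.

Step 21
Reactants: 27 (4S,5S,8S,9S,10R,13S)-18-benzyloxy-15-(tert-butyldiphenylsilyloxy)-17-norlabdan-8-ol
Product: 28 (4S,5S,9S,10R,13S)-18-benzyloxy-15-(tert-butyldiphenylsilyloxy)-17-norlabdan-8-one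
Conditions: Dess–Martin periodinane, CH2Cl2, rt
Reagents that add atoms: none
Why: Dess–Martin oxidation gives the C8 ketone, in which C9 is α to the carbonyl but already holds its side chain in the thermodynamically preferred equatorial position.

Step 22
Reactants: 28 (4S,5S,9S,10R,13S)-18-benzyloxy-15-(tert-butyldiphenylsilyloxy)-17-norlabdan-8-one
Product: 29 (4S,5S,9R,10S,13S)-18-benzyloxy-15-(tert-butyldiphenylsilyloxy)labd-8(17)-ene
Conditions: Ph3PCH3Br, KOt-Bu, toluene, 90 °C
Reagents that add atoms: methyltriphenylphosphonium bromide C[P+](c1ccccc1)(c1ccccc1)c1ccccc1.[Br-]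
Why: Wittig methylenation of the hindered ketone with excess ylide brings in C17, and any enolisation toward C9 returns the more stable equatorial epimer (the changed C9 and C10 descriptors reflect sequence-rule priorities only).

Step 23
Reactants: 29 (4S,5S,9R,10S,13S)-18-benzyloxy-15-(tert-butyldiphenylsilyloxy)labd-8(17)-ene
Product: 30 (4S,5S,8S,9S,10R,13S)-18-benzyloxy-15-(tert-butyldiphenylsilyloxy)-8,17-epoxylabdane
Conditions: m-CPBA, CH2Cl2, 0 °C
Reagents that add atoms: 3-chloroperbenzoic acid OOC(=O)c1cccc(Cl)c1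
Why: In this Prilezhaev epoxidation the peracid should approach the exocyclic alkene from its equatorial side, anti to the axial C20 methyl, which places the epoxide oxygen equatorial and the C17 methylene axial on C8.

Step 24
Reactants: 30 (4S,5S,8S,9S,10R,13S)-18-benzyloxy-15-(tert-butyldiphenylsilyloxy)-8,17-epoxylabdane
Product: 31 (4S,5S,8S,9S,10R,13S)-18-benzyloxy-15-(tert-butyldiphenylsilyloxy)labdan-8-ol
Conditions: LiBHEt3, THF, 0 °C to rt
Reagents that add atoms: none
Why: SN2 hydride opening of the spiro-epoxide at its primary carbon C17 leaves the C8–O bond intact and so turns the epoxide configuration into the equatorial tertiary C8 alcohol with an axial C17 methyl.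

Step 25
Reactants: 31 (4S,5S,8S,9S,10R,13S)-18-benzyloxy-15-(tert-butyldiphenylsilyloxy)labdan-8-ol
Product: 32 (4S,5S,8S,9S,10R,13S)-15-(tert-butyldiphenylsilyloxy)labdane-8,18-diol
Conditions: H2 (1 atm), Pd/C, EtOAc–EtOH, rt
Reagents that add atoms: none
Why: Catalytic hydrogenolysis of the benzyl ether frees the primary C18 hydroxyl while the silyl ether and the tertiary alcohol are inert.

Step 26
Reactants: 33 angelic acid; 32 (4S,5S,8S,9S,10R,13S)-15-(tert-butyldiphenylsilyloxy)labdane-8,18-diol
Product: 35 (4S,5S,8S,9S,10R,13S)-15-(tert-butyldiphenylsilyloxy)-8-hydroxylabdan-18-yl (Z)-2-methylbut-2-enoate, via mixed anhydride 34 (not isolated)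
Conditions: 2,4,6-trichlorobenzoyl chloride, Et3N, toluene, rt; then 32, toluene, 75 °C
Reagents that add atoms: none
Why: Yamaguchi-type esterification through the 2,4,6-trichlorobenzoyl mixed anhydride, run without a nucleophilic catalyst, should acylate only the primary C18 hydroxyl (the tertiary C8 hydroxyl is too hindered) and keep the (Z)-geometry of the angeloyl group.

Step 27
Reactants: 35 (4S,5S,8S,9S,10R,13S)-15-(tert-butyldiphenylsilyloxy)-8-hydroxylabdan-18-yl (Z)-2-methylbut-2-enoate
Product: 36 (4S,5S,8S,9S,10R,13S)-8,15-dihydroxylabdan-18-yl (Z)-2-methylbut-2-enoate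
Conditions: HF·pyridine, pyridine, THF, 0 °C to rt
Reagents that add atoms: none
Why: Buffered fluoride desilylation removes the TBDPS group under non-basic conditions, which should neither isomerise or cleave the angelate nor dehydrate the tertiary alcohol.

**Compound list**

1 | 5-chloropent-1-yne | C#CCCCCl | starting material
2 | (E)-(5-chloro-2-methylpent-1-en-1-yl)dimethylalane | C[Al](C)/C=C(\C)CCCCl | intermediate (not isolated)
3 | (E)-6-chloro-3-methylhex-2-en-1-ol | OC/C=C(\C)CCCCl | intermediate
4 | (E)-tert-butyl[(6-chloro-3-methylhex-2-en-1-yl)oxy]diphenylsilane | CC(C)(C)[Si](c1ccccc1)(c1ccccc1)OC/C=C(\C)CCCCl | intermediate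
5 | diethyl methylmalonate | CCOC(=O)C(C)C(=O)OCC | starting material
6 | sodium enolate of diethyl methylmalonate | [Na+].CCOC(=O)[C-](C)C(=O)OCC | intermediate (not isolated)
7 | diethyl 2-[(E)-6-(tert-butyldiphenylsilyloxy)-4-methylhex-4-en-1-yl]-2-methylmalonate | CC(C)(C)[Si](c1ccccc1)(c1ccccc1)OC/C=C(\C)CCCC(C)(C(=O)OCC)C(=O)OCC | intermediate
8 | 2-[(E)-6-(tert-butyldiphenylsilyloxy)-4-methylhex-4-en-1-yl]-2-methylpropane-1,3-diol | CC(C)(C)[Si](c1ccccc1)(c1ccccc1)OC/C=C(\C)CCCC(C)(CO)CO | intermediate
9 | (2R,6E)-8-(tert-butyldiphenylsilyloxy)-2-(hydroxymethyl)-2,6-dimethyloct-6-en-1-yl acetate | CC(C)(C)[Si](c1ccccc1)(c1ccccc1)OC/C=C(\C)CCC[C@](C)(CO)COC(C)=O | intermediate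
10 | (2R,6E)-2-(benzyloxymethyl)-8-(tert-butyldiphenylsilyloxy)-2,6-dimethyloct-6-en-1-yl acetate | CC(C)(C)[Si](c1ccccc1)(c1ccccc1)OC/C=C(\C)CCC[C@](C)(COCc1ccccc1)COC(C)=O | intermediate
11 | (2S,6E)-2-(benzyloxymethyl)-8-(tert-butyldiphenylsilyloxy)-2,6-dimethyloct-6-en-1-ol | CC(C)(C)[Si](c1ccccc1)(c1ccccc1)OC/C=C(\C)CCC[C@](C)(COCc1ccccc1)CO | intermediate
12 | (2R,6E)-2-(benzyloxymethyl)-8-(tert-butyldiphenylsilyloxy)-2,6-dimethyloct-6-enal | CC(C)(C)[Si](c1ccccc1)(c1ccccc1)OC/C=C(\C)CCC[C@](C)(COCc1ccccc1)C=O | intermediate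
13 | tert-butyl{[(2E,7S,8E)-7-(benzyloxymethyl)-3,7-dimethylundeca-2,8,10-trien-1-yl]oxy}diphenylsilane | CC(C)(C)[Si](c1ccccc1)(c1ccccc1)OC/C=C(\C)CCC[C@](C)(COCc1ccccc1)/C=C/C=C | intermediate
14 | (2E,7S,8E)-7-(benzyloxymethyl)-3,7-dimethylundeca-2,8,10-trien-1-ol | OC/C=C(\C)CCC[C@](C)(COCc1ccccc1)/C=C/C=C | intermediate
15 | (2E,7S,8E)-7-(benzyloxymethyl)-3,7-dimethylundeca-2,8,10-trienal (key-step precursor) | O=C/C=C(\C)CCC[C@](C)(COCc1ccccc1)/C=C/C=C | intermediate
16 | (4S,5S,9R,10R)-18-benzyloxy-12,13,14,15,16,17-hexanorlabd-6-en-11-al (trans-octalin aldehyde; C11 cis to C20, H5 and CH2OBn trans to C20) | c1ccccc1COC[C@@]2(C)CCC[C@]3(C)[C@@H]2C=CC[C@H]3C=O | intermediate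
17 | (4S,5S,9R,10R)-18-benzyloxy-12,13,14,15,16,17-hexanorlabdan-11-al | c1ccccc1COC[C@@]2(C)CCC[C@]3(C)[C@@H]2CCC[C@H]3C=O | intermediate
18 | (4S,5S,10R)-18-benzyloxy-12,13,14,15,16,17-hexanorlabd-8-en-11-al | c1ccccc1COC[C@@]2(C)CCC[C@]3(C)[C@@H]2CCC=C3C=O | intermediate
19 | (4S,5S,10R)-18-benzyloxy-12,13,14,15,16,17-hexanorlabd-8-en-11-ol | c1ccccc1COC[C@@]2(C)CCC[C@]3(C)[C@@H]2CCC=C3CO | intermediate
20 | (4S,5S,10R)-18-benzyloxy-11-bromo-12,13,14,15,16,17-hexanorlabd-8-ene | c1ccccc1COC[C@@]2(C)CCC[C@]3(C)[C@@H]2CCC=C3CBr | intermediate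
21 | (R)-2-methylbutane-1,4-diol | OC[C@H](C)CCO | starting material
22 | (R)-4-(tert-butyldiphenylsilyloxy)-2-methylbutan-1-ol | OC[C@H](C)CCO[Si](c1ccccc1)(c1ccccc1)C(C)(C)C | intermediate
23 | (R)-(4-bromo-3-methylbutoxy)(tert-butyl)diphenylsilane | BrC[C@H](C)CCO[Si](c1ccccc1)(c1ccccc1)C(C)(C)C | intermediate
24 | (R)-[4-(tert-butyldiphenylsilyloxy)-2-methylbutyl]magnesium bromide | Br[Mg]C[C@H](C)CCO[Si](c1ccccc1)(c1ccccc1)C(C)(C)C | intermediate (not isolated)
25 | (4S,5S,10R,13S)-18-benzyloxy-15-(tert-butyldiphenylsilyloxy)-17-norlabd-8-ene | c1ccccc1COC[C@@]2(C)CCC[C@]3(C)[C@@H]2CCC=C3CC[C@H](C)CCO[Si](c1ccccc1)(c1ccccc1)C(C)(C)C | intermediate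
26 | 8-boryl adduct of 25 (BH2 on C8 and H on C9, both anti to C20) | c1ccccc1COC[C@@]2(C)CCC[C@]3(C)[C@@H]2CC[C@H]([BH2])[C@H]3CC[C@H](C)CCO[Si](c1ccccc1)(c1ccccc1)C(C)(C)C | intermediate (not isolated)
27 | (4S,5S,8S,9S,10R,13S)-18-benzyloxy-15-(tert-butyldiphenylsilyloxy)-17-norlabdan-8-ol | c1ccccc1COC[C@@]2(C)CCC[C@]3(C)[C@@H]2CC[C@H](O)[C@H]3CC[C@H](C)CCO[Si](c1ccccc1)(c1ccccc1)C(C)(C)C | intermediate
28 | (4S,5S,9S,10R,13S)-18-benzyloxy-15-(tert-butyldiphenylsilyloxy)-17-norlabdan-8-one | c1ccccc1COC[C@@]2(C)CCC[C@]3(C)[C@@H]2CCC(=O)[C@H]3CC[C@H](C)CCO[Si](c1ccccc1)(c1ccccc1)C(C)(C)C | intermediate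
29 | (4S,5S,9R,10S,13S)-18-benzyloxy-15-(tert-butyldiphenylsilyloxy)labd-8(17)-ene | c1ccccc1COC[C@@]2(C)CCC[C@]3(C)[C@@H]2CCC(=C)[C@H]3CC[C@H](C)CCO[Si](c1ccccc1)(c1ccccc1)C(C)(C)C | intermediate
30 | (4S,5S,8S,9S,10R,13S)-18-benzyloxy-15-(tert-butyldiphenylsilyloxy)-8,17-epoxylabdane (oxygen equatorial, anti to C20) | c1ccccc1COC[C@@]2(C)CCC[C@]3(C)[C@@H]2CC[C@]4(OC4)[C@H]3CC[C@H](C)CCO[Si](c1ccccc1)(c1ccccc1)C(C)(C)C | intermediate
31 | (4S,5S,8S,9S,10R,13S)-18-benzyloxy-15-(tert-butyldiphenylsilyloxy)labdan-8-ol | c1ccccc1COC[C@@]2(C)CCC[C@]3(C)[C@@H]2CC[C@](C)(O)[C@H]3CC[C@H](C)CCO[Si](c1ccccc1)(c1ccccc1)C(C)(C)C | intermediate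
32 | (4S,5S,8S,9S,10R,13S)-15-(tert-butyldiphenylsilyloxy)labdane-8,18-diol | OC[C@@]1(C)CCC[C@]2(C)[C@@H]1CC[C@](C)(O)[C@H]2CC[C@H](C)CCO[Si](c1ccccc1)(c1ccccc1)C(C)(C)C | intermediate
33 | angelic acid, (Z)-2-methylbut-2-enoic acid | C/C=C(/C)C(O)=O | starting material
34 | angelic 2,4,6-trichlorobenzoic anhydride | C/C=C(/C)C(=O)OC(=O)c1c(Cl)cc(Cl)cc1Cl | intermediate (not isolated)
35 | (4S,5S,8S,9S,10R,13S)-15-(tert-butyldiphenylsilyloxy)-8-hydroxylabdan-18-yl (Z)-2-methylbut-2-enoate | C/C=C(/C)C(=O)OC[C@@]1(C)CCC[C@]2(C)[C@@H]1CC[C@](C)(O)[C@H]2CC[C@H](C)CCO[Si](c1ccccc1)(c1ccccc1)C(C)(C)C | intermediate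
36 | (4S,5S,8S,9S,10R,13S)-8,15-dihydroxylabdan-18-yl (Z)-2-methylbut-2-enoate, CNP0150844.1 | C/C=C(/C)C(=O)OC[C@@]1(C)CCC[C@]2(C)[C@@H]1CC[C@](C)(O)[C@H]2CC[C@H](C)CCO | target

**Step count and risks**

Total step count: 27. Longest linear sequence: 25 steps (steps 1–16 and 19–27); steps 17–18 prepare the C12–C16 fragment.

Steps most likely to fail:

1. Step 12 (bears the label "Proposed new method:"). The bulky chiral boron cation may not activate the hindered β,β-disubstituted enal enough, so that the cycloaddition is slow and acid-induced oligomerisation of the diene takes over, or the face selection against the C4 centre may be poor. The fallback uses known chemistry and gives up catalyst control for cationic activation, substrate control and a separation. It sets out from 15, which is converted with 1,2-bis(trimethylsilyloxy)ethane and catalytic TMSOTf (CH2Cl2, −78 °C) into the trienal ethylene acetal F1. Catalytic TfOH (CH2Cl2, −78 to −40 °C) then opens the dioxolane to an alkoxyallyl cation that undergoes the ionic Diels–Alder reaction, a mode of dienophile activation known to overcome β-substitution. This should give the trans-fused octalin acetal F2 together with its diastereomer of opposite ring-fusion configuration F3, which is removed by chromatography. Hydrolysis of F2 (PPTS, acetone–water) brings the route back at 16.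

2. Step 5. The enzyme may discriminate poorly between the enantiotopic hydroxymethyl groups (a methyl group against a long chain on the prochiral carbon), acylation may run on to the diacetate, or acyl migration may erode the enantiomeric purity. The fallback desymmetrises the malonate instead of the diol and sets out from 7. An esterase chosen by screening (pH 7 phosphate buffer, DMSO co-solvent) is taken to hydrolyse one ester to the malonic half-ester F4. LiBH4 (THF) reduces the remaining ester in the presence of the carboxylate to the hydroxy acid F5. NaH and BnBr (DMF) give the benzyl ether benzyl ester F6, and LiAlH4 (THF) reduces this ester, which brings the route back at 11.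

3. Step 19. The allylic substitution may lose its regiocontrol (attack at C8 with shift of the double bond to C9=C11), or the allylic bromide may be reduced or homocoupled. The fallback makes C11–C12 by olefination and sets out from 18 and 23. PPh3 (MeCN, reflux) converts 23 into the phosphonium bromide F7, and NaN(SiMe3)2 (THF, −78 °C) gives the ylide F8, which is condensed with enal 18 to the (11Z)-8,11-diene F9. Diimide (from 2-nitrobenzenesulfonyl hydrazide and Et3N, CH2Cl2), which reduces a disubstituted alkene far faster than a trisubstituted one, should saturate C11=C12 only and bring the route back at 25.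

Further compounds
F1 | step 12 | 2-[(1E,6S,7E)-6-(benzyloxymethyl)-2,6-dimethyldeca-1,7,9-trien-1-yl]-1,3-dioxolane | O1CCOC1/C=C(\C)CCC[C@](C)(COCc1ccccc1)/C=C/C=C
F2 | step 12 | ethylene acetal of 16, (4S,5S,9R,10R)-18-benzyloxy-11,11-(ethylenedioxy)-12,13,14,15,16,17-hexanorlabd-6-ene | c1ccccc1COC[C@@]2(C)CCC[C@]3(C)[C@@H]2C=CC[C@H]3C4OCCO4
F3 | step 12 | diastereomer of F2 with inverted C5, C9 and C10 (CH2OBn cis to C20) | c1ccccc1COC[C@@]2(C)CCC[C@@]3(C)[C@H]2C=CC[C@@H]3C4OCCO4
F4 | step 5 | (2S,6E)-8-(tert-butyldiphenylsilyloxy)-2-(ethoxycarbonyl)-2,6-dimethyloct-6-enoic acid | CC(C)(C)[Si](c1ccccc1)(c1ccccc1)OC/C=C(\C)CCC[C@](C)(C(=O)OCC)C(O)=O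
F5 | step 5 | (2R,6E)-8-(tert-butyldiphenylsilyloxy)-2-(hydroxymethyl)-2,6-dimethyloct-6-enoic acid | CC(C)(C)[Si](c1ccccc1)(c1ccccc1)OC/C=C(\C)CCC[C@](C)(CO)C(O)=O
F6 | step 5 | benzyl (2R,6E)-2-(benzyloxymethyl)-8-(tert-butyldiphenylsilyloxy)-2,6-dimethyloct-6-enoate | CC(C)(C)[Si](c1ccccc1)(c1ccccc1)OC/C=C(\C)CCC[C@](C)(COCc1ccccc1)C(=O)OCc1ccccc1
F7 | step 19 | (R)-[4-(tert-butyldiphenylsilyloxy)-2-methylbutyl]triphenylphosphonium bromide | [Br-].c1ccccc1[P+](c1ccccc1)(c1ccccc1)C[C@H](C)CCO[Si](c1ccccc1)(c1ccccc1)C(C)(C)C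
F8 | step 19 | (R)-[4-(tert-butyldiphenylsilyloxy)-2-methylbutylidene]triphenylphosphorane | c1ccccc1P(c1ccccc1)(c1ccccc1)=C[C@H](C)CCO[Si](c1ccccc1)(c1ccccc1)C(C)(C)C
F9 | step 19 | (4S,5S,10R,11Z,13R)-18-benzyloxy-15-(tert-butyldiphenylsilyloxy)-17-norlabda-8,11-diene (C13 arranged in space as in 25) | c1ccccc1COC[C@@]2(C)CCC[C@]3(C)[C@@H]2CCC=C3/C=C\[C@H](C)CCO[Si](c1ccccc1)(c1ccccc1)C(C)(C)C
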